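**Plan**

- Cuts, in chroman numbering (O1, C2, C3, C4, C4a, C5–C8, C8a): C8–prenyl (back to an O5 prenyl ether), C4a–C5 (opening the benzene ring to an acyclic S-phenyl thioester), O–CH3 at C7, C6–C7 (crossed Claisen), C8–C8a (acetate enolate on a δ-lactone), C4–C4a (cross-metathesis) and C2–C3 (crotylation).
- Forward: the oxane ring is made first, as a trans-5,6-dimethyl δ-lactone; the chain C4a–C8a–C8–C7–C6–C5 is then joined by two Claisen-type C–C bond formations; the benzene ring closes in step 11; the prenyl group is then moved from O5 to C8 and the ester is saponified.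
- Enabling feature: C5, C7 and C8a are the carbonyl carbons of a 3,5-dioxoacyl chain C5–C6–C7–C8–C8a–C4a, and the target already carries their oxygens differentiated as free OH, OMe and ring O1. The chain can therefore be carried as thioester, methyl enol ether and cyclic enol ether and folded by forming C4a–C5 through a dienylketene.
- Stereochemistry: C2 and C3 (trans) come from a reagent-controlled anti crotylboration of acetaldehyde; the side-chain centre comes from catalytic desymmetrisation of 3-propylglutaric anhydride. Both are fixed before the fragments are joined and no stereocentre is made afterwards.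

Key step: step 11

Assumption: the dihydroquinidine-derived catalyst (DHQD)2AQN is taken to open 3-alkylglutaric anhydrides in the sense that gives the (S)-hemiester 16; were the sense the opposite, its dihydroquinine-derived pseudoenantiomer (DHQ)2AQN would be used in step 7 with nothing else changed.

**Route**

Step 1
Reactants: 1 acetaldehyde; 2 trans-but-2-ene
Product: 5 (2S,3R)-3-methylpent-4-en-2-ol, via (E)-crotyldiisopinocampheylborane 3 (not isolated), via dialkylborinate 4 (not isolated)
Conditions: 2, KOt-Bu, n-BuLi, THF, −78 to −45 °C; (+)-Ipc2BOMe [B-methoxydiisopinocampheylborane made from (−)-α-pinene], −78 °C; BF3·OEt2, −78 °C; 1, −78 °C; then NaOH, H2O2, 0 °C to rt; distillation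
Reagents that add atoms: none
Why: Brown crotylboration, in which the (E)-crotylborane reacts through a chair Zimmerman–Traxler transition state to give the anti adduct and the isopinocampheyl groups of the (−)-α-pinene series direct attack to the Re face of the aldehyde, so that the carbinol carbon should be set as S and the methyl-bearing carbon as R (the later C2 and C3 of the chroman).

Step 2
Reactants: 5 (2S,3R)-3-methylpent-4-en-2-ol; 6 methyl acrylate
Product: 7 methyl (2E,4R,5S)-5-hydroxy-4-methylhex-2-enoate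
Conditions: second-generation Hoveyda–Grubbs catalyst [RuCl2(H2IMes)(=CH-2-(i-PrO)C6H4)] (5 mol%), methyl acrylate (4 equiv), CH2Cl2, 40 °C
Reagents that add atoms: none
Why: Olefin cross-metathesis of a terminal alkene with an acrylate, which should favour the cross product because the acrylate homodimerises slowly; the alkene geometry is of no consequence since it is saturated in step 3, and the stereocentres are not touched.

Step 3
Reactants: 7 methyl (2E,4R,5S)-5-hydroxy-4-methylhex-2-enoate
Product: 9 (5R,6S)-5,6-dimethyloxan-2-one, via hydroxy ester 8 (not isolated)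
Conditions: H2 (1 atm), Pd/C, EtOAc, rt; filter; TsOH·H2O (cat.), toluene, 50 °C
Reagents that add atoms: none
Why: Catalytic hydrogenation of the conjugated alkene followed by acid-catalysed lactonisation of the δ-hydroxy ester, an acyl substitution that leaves both stereocentres as they are and should give the trans-5,6-dimethyl δ-lactone.

Step 4
Reactants: 9 (5R,6S)-5,6-dimethyloxan-2-one; 10 ethyl acetate
Product: 12 ethyl (2E)-2-[(5R,6S)-5,6-dimethyloxan-2-ylidene]acetate, via hemiketal adduct 11 (not isolated)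
Conditions: LiN(SiMe3)2, EtOAc, THF, −78 °C; 9, −78 °C; aq NH4Cl; crude adduct, TsOH·H2O (5 mol%), 4 Å MS, toluene, 80 °C
Reagents that add atoms: none
Why: Claisen-type addition of the lithium enolate of ethyl acetate to the δ-lactone, which stops at the lactol stage, followed by acid-catalysed dehydration through the ring oxocarbenium ion to the conjugated exocyclic enol ether in its more stable E form; the C6–O bond is never broken, so the carbinol configuration is kept.

Step 5
Reactants: 12 ethyl (2E)-2-[(5R,6S)-5,6-dimethyloxan-2-ylidene]acetate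
Product: 13 (2E)-2-[(5R,6S)-5,6-dimethyloxan-2-ylidene]acetic acid
Conditions: LiOH·H2O, THF/MeOH/H2O, 50 °C; then cold 1 M HCl to pH 4–5 at 0 °C, rapid extraction; used crude
Reagents that add atoms: lithium hydroxide (hydroxide oxygen), [Li+].[OH-]
Why: Saponification of a vinylogous carbonate ester, whose carboxylate is stable to base and whose enol ether, deactivated toward protonation by conjugation with the carboxyl group, should survive a brief cold acidification.

Step 6
Reactants: 13 (2E)-2-[(5R,6S)-5,6-dimethyloxan-2-ylidene]acetic acid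
Product: 14 (2E)-1-(1H-benzotriazol-1-yl)-2-[(5R,6S)-5,6-dimethyloxan-2-ylidene]ethan-1-one
Conditions: 1H-benzotriazole, DCC, CH2Cl2, 0 °C to rt
Reagents that add atoms: 1H-benzotriazole, c1ccc2[nH]nnc2c1
Why: Carbodiimide coupling of the acid with benzotriazole, which should give a storable N-acylbenzotriazole under neutral conditions that spare the enol ether and provides the acyl donor for the crossed Claisen condensation of step 9.

Step 7
Reactants: 15 3-propylglutaric anhydride (4-propyloxane-2,6-dione)
Product: 16 (3S)-3-(2-methoxy-2-oxoethyl)hexanoic acid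
Conditions: (DHQD)2AQN [hydroquinidine anthraquinone-1,4-diyl diether] (0.3 equiv), MeOH (10 equiv), Et2O, −40 °C; catalyst removed by acid wash
Reagents that add atoms: methanol, CO
Why: Cinchona-alkaloid-catalysed desymmetrising alcoholysis of a prochiral cyclic anhydride (general-base catalysis by the quinuclidine nitrogen), which distinguishes the two enantiotopic carbonyl groups and so sets the side-chain stereocentre; the enantiomeric purity could be raised by crystallising a salt of 16 with a chiral amine.

Step 8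
Reactants: 16 (3S)-3-(2-methoxy-2-oxoethyl)hexanoic acid; 17 thiophenol
Product: 18 methyl (3R)-3-[2-oxo-2-(phenylsulfanyl)ethyl]hexanoate
Conditions: DCC, DMAP (5 mol%), CH2Cl2, 0 °C to rt
Reagents that add atoms: none
Why: Steglich thioesterification of the free acid arm; the stereocentre is β to both carbonyl groups and cannot epimerise, and its descriptor changes from S to R only because the thioester arm now outranks the ester arm.

Step 9
Reactants: 18 methyl (3R)-3-[2-oxo-2-(phenylsulfanyl)ethyl]hexanoate; 14 (2E)-1-(1H-benzotriazol-1-yl)-2-[(5R,6S)-5,6-dimethyloxan-2-ylidene]ethan-1-one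
Product: 19 methyl (3R)-3-{(2RS)-4-[(2E,5R,6S)-5,6-dimethyloxan-2-ylidene]-1,3-dioxo-1-(phenylsulfanyl)butan-2-yl}hexanoate
Conditions: MgBr2·OEt2 (3 equiv), i-Pr2NEt (4 equiv), CH2Cl2, rt
Reagents that add atoms: none
Why: Soft-enolisation crossed Claisen condensation, in which magnesium coordination lets the amine deprotonate the thioester α-CH2 in preference to the far less acidic methyl ester and the enolate is C-acylated by the acylbenzotriazole (forming C6–C7), the product being held as its magnesium chelate; the new centre between the carbonyl groups forms as a mixture and is removed in step 10.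

Step 10
Reactants: 19 methyl (3R)-3-{(2RS)-4-[(2E,5R,6S)-5,6-dimethyloxan-2-ylidene]-1,3-dioxo-1-(phenylsulfanyl)butan-2-yl}hexanoate
Product: 20 S-phenyl (2Z)-3-methoxy-2-[(3R)-1-methoxy-1-oxohexan-3-yl]-4-[(2E,5R,6S)-5,6-dimethyloxan-2-ylidene]but-2-enethioate
Conditions: LiN(SiMe3)2 (1.05 equiv), toluene, −78 °C; MeOTf (1.3 equiv), −78 to 0 °C; Et3N quench
Reagents that add atoms: methyl trifluoromethanesulfonate, COS(=O)(=O)C(F)(F)F
Why: O-Alkylation of a β-dicarbonyl enolate by a hard methylating agent, favoured because the carbon between the carbonyl groups is shielded by the branched side chain and the vinylogous-ester oxygen is the most electron-rich site; alkylation of the lithium chelate should place OMe cis to the thioester carbonyl (2Z), a geometry that is in any case erased in step 11.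

Step 11
Reactants: 20 S-phenyl (2Z)-3-methoxy-2-[(3R)-1-methoxy-1-oxohexan-3-yl]-4-[(2E,5R,6S)-5,6-dimethyloxan-2-ylidene]but-2-enethioate
Product: 23 methyl (3R)-3-[(2S,3R)-5-hydroxy-7-methoxy-2,3-dimethyl-3,4-dihydro-2H-chromen-6-yl]hexanoate, via dienylketene 21 (not isolated), via cyclohexadienone 22 (not isolated)
Conditions: AgOCOCF3 (1.5 equiv), Et3N (3 equiv), 4 Å MS, THF (0.01 M), 0 °C to rt, dark
Reagents that add atoms: none
Why: Proposed new method: silver binds the sulfur of 20 and, pushed by the C7 methoxy group and the ring oxygen through the dienoyl system, AgSPh departs to leave a donor-stabilised acylium (ketene–oxocarbenium) ion whose ring CH2 next to the oxocarbenium carbon is deprotonated by Et3N to give dienylketene 21; the closest known reaction types are the silver-promoted conversion of β-keto thioesters into acylketenes, the amine dehydrohalogenation of unsaturated acyl halides to conjugated ketenes, and the thermal 6π electrocyclisation of dienylketenes to phenols. The benzene ring closes by disrotatory 6π electrocyclisation that joins C4a to the ketene carbon C5, and dienone 22 then enolises to the arene, so that the thioester carbonyl ends as the free C5 phenol. No stereocentre is created: the sp3 centre at C4a of 22 is lost on enolisation, and C2, C3 and the side-chain centre lie outside the reacting π system. The step needs closure through carbon and not through O1, and a cis arrangement of C6 and C8a about the C7=C8 bond of the ketene; the E-configured ylidene places the ring CH2, not the ring oxygen, on the side of the acyl carbon, and both alkene geometries of 20 become single bonds in 21. A ketene of the wrong C7=C8 geometry can return to the acylium ion by reversible addition of trifluoroacetate or Et3N and should be drained through the productive isomer.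

Step 12
Reactants: 23 methyl (3R)-3-[(2S,3R)-5-hydroxy-7-methoxy-2,3-dimethyl-3,4-dihydro-2H-chromen-6-yl]hexanoate; 24 1-bromo-3-methylbut-2-ene (prenyl bromide)
Product: 25 methyl (3R)-3-{(2S,3R)-7-methoxy-2,3-dimethyl-5-[(3-methylbut-2-en-1-yl)oxy]-3,4-dihydro-2H-chromen-6-yl}hexanoate
Conditions: K2CO3 (3 equiv), acetone, 50 °C
Reagents that add atoms: none
Why: Williamson etherification of the C5 phenoxide by a reactive allylic bromide, which should outrun attack of the phenoxide on the neighbouring methyl ester.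

Step 13
Reactants: 25 methyl (3R)-3-{(2S,3R)-7-methoxy-2,3-dimethyl-5-[(3-methylbut-2-en-1-yl)oxy]-3,4-dihydro-2H-chromen-6-yl}hexanoate
Product: 28 methyl (3R)-3-[(2S,3R)-5-hydroxy-7-methoxy-2,3-dimethyl-8-(3-methylbut-2-en-1-yl)-3,4-dihydro-2H-chromen-6-yl]hexanoate, via ortho-dienone 26 (not isolated), via para-dienone 27 (not isolated)
Conditions: N,N-diethylaniline, 185 °C, sealed tube, argon
Reagents that add atoms: none
Why: para-Claisen rearrangement: the aromatic Claisen shift can only reach a substituted ortho carbon (C4a), the resulting dienone cannot enolise and hands the 1,1-dimethylallyl group on by a Cope shift to C8, the only unsubstituted ring carbon, where enolisation restores the phenol and leaves a normal prenyl group.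

Step 14
Reactants: 28 methyl (3R)-3-[(2S,3R)-5-hydroxy-7-methoxy-2,3-dimethyl-8-(3-methylbut-2-en-1-yl)-3,4-dihydro-2H-chromen-6-yl]hexanoate
Product: 29 (3R)-3-[(2S,3R)-5-hydroxy-7-methoxy-2,3-dimethyl-8-(3-methylbut-2-en-1-yl)-3,4-dihydro-2H-chromen-6-yl]hexanoic acid
Conditions: LiOH·H2O (5 equiv), THF/MeOH/H2O, 40 °C; then 1 M HCl to pH 4 at 0 °C, immediate extraction
Reagents that add atoms: lithium hydroxide (hydroxide oxygen), [Li+].[OH-]
Why: Saponification of the methyl ester; no stereocentre is α to a carbonyl group, any lactonisation onto O5 that occurred earlier is reversed by the same hydroxide, and brief cold acidification should release the hydroxy acid without closing the lactone.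

**Compound list**

1 | acetaldehyde | CC=O | starting material
2 | trans-but-2-ene | C/C=C/C | starting material
3 | [(2E)-but-2-en-1-yl]bis[(1S,2R,3S,5S)-2,6,6-trimethylbicyclo[3.1.1]heptan-3-yl]borane | C/C=C/CB([C@H]1C[C@H]2C[C@@H]([C@@H]1C)C2(C)C)[C@H]1C[C@H]2C[C@@H]([C@@H]1C)C2(C)C | intermediate
4 | (2S,3R)-3-methylpent-4-en-2-yl bis[(1S,2R,3S,5S)-2,6,6-trimethylbicyclo[3.1.1]heptan-3-yl]borinate | C=C[C@@H](C)[C@H](C)OB([C@H]1C[C@H]2C[C@@H]([C@@H]1C)C2(C)C)[C@H]1C[C@H]2C[C@@H]([C@@H]1C)C2(C)C | intermediate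
5 | (2S,3R)-3-methylpent-4-en-2-ol | C=C[C@@H](C)[C@H](C)O | intermediate
6 | methyl acrylate | C=CC(=O)OC | starting material
7 | methyl (2E,4R,5S)-5-hydroxy-4-methylhex-2-enoate | COC(=O)/C=C/[C@@H](C)[C@H](C)O | intermediate
8 | methyl (4R,5S)-5-hydroxy-4-methylhexanoate | COC(=O)CC[C@@H](C)[C@H](C)O | intermediate
9 | (5R,6S)-5,6-dimethyloxan-2-one | O=C1CC[C@@H](C)[C@H](C)O1 | intermediate
10 | ethyl acetate | CCOC(C)=O | starting material
11 | ethyl 2-[(2RS,5R,6S)-2-hydroxy-5,6-dimethyloxan-2-yl]acetate | CCOC(=O)CC1(O)CC[C@@H](C)[C@H](C)O1 | intermediate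
12 | ethyl (2E)-2-[(5R,6S)-5,6-dimethyloxan-2-ylidene]acetate | CCOC(=O)/C=C1\CC[C@@H](C)[C@H](C)O1 | intermediate
13 | (2E)-2-[(5R,6S)-5,6-dimethyloxan-2-ylidene]acetic acid | OC(=O)/C=C1\CC[C@@H](C)[C@H](C)O1 | intermediate
14 | (2E)-1-(1H-benzotriazol-1-yl)-2-[(5R,6S)-5,6-dimethyloxan-2-ylidene]ethan-1-one | O=C(/C=C1\CC[C@@H](C)[C@H](C)O1)n1nnc2ccccc21 | intermediate
15 | 3-propylglutaric anhydride (4-propyloxane-2,6-dione) | CCCC1CC(=O)OC(=O)C1 | starting material
16 | (3S)-3-(2-methoxy-2-oxoethyl)hexanoic acid | CCC[C@H](CC(=O)OC)CC(=O)O | intermediate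
17 | thiophenol | Sc1ccccc1 | starting material
18 | methyl (3R)-3-[2-oxo-2-(phenylsulfanyl)ethyl]hexanoate | CCC[C@H](CC(=O)OC)CC(=O)Sc1ccccc1 | intermediate
19 | methyl (3R)-3-{(2RS)-4-[(2E,5R,6S)-5,6-dimethyloxan-2-ylidene]-1,3-dioxo-1-(phenylsulfanyl)butan-2-yl}hexanoate | CCC[C@H](CC(=O)OC)C(C(=O)Sc1ccccc1)C(=O)/C=C1\CC[C@@H](C)[C@H](C)O1 | intermediate
20 | S-phenyl (2Z)-3-methoxy-2-[(3R)-1-methoxy-1-oxohexan-3-yl]-4-[(2E,5R,6S)-5,6-dimethyloxan-2-ylidene]but-2-enethioate | CCC[C@H](CC(=O)OC)/C(C(=O)Sc1ccccc1)=C(OC)\C=C2/CC[C@@H](C)[C@H](C)O2 | intermediate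
21 | methyl (3R)-3-{(3E)-4-[(2S,3R)-2,3-dimethyl-3,4-dihydro-2H-pyran-6-yl]-3-methoxy-1-oxobuta-1,3-dien-2-yl}hexanoate | CCC[C@H](CC(=O)OC)C(=C=O)/C(OC)=C\C1=CC[C@@H](C)[C@H](C)O1 | intermediate
22 | methyl (3R)-3-[(2S,3R,4aRS)-7-methoxy-2,3-dimethyl-5-oxo-3,4,4a,5-tetrahydro-2H-chromen-6-yl]hexanoate | CCC[C@H](CC(=O)OC)C1=C(OC)C=C2O[C@@H](C)[C@H](C)CC2C1=O | intermediate
23 | methyl (3R)-3-[(2S,3R)-5-hydroxy-7-methoxy-2,3-dimethyl-3,4-dihydro-2H-chromen-6-yl]hexanoate | CCC[C@H](CC(=O)OC)c1c(O)c2c(cc1OC)O[C@@H](C)[C@H](C)C2 | intermediate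
24 | 1-bromo-3-methylbut-2-ene | CC(C)=CCBr | starting material
25 | methyl (3R)-3-{(2S,3R)-7-methoxy-2,3-dimethyl-5-[(3-methylbut-2-en-1-yl)oxy]-3,4-dihydro-2H-chromen-6-yl}hexanoate | CCC[C@H](CC(=O)OC)c1c(OCC=C(C)C)c2c(cc1OC)O[C@@H](C)[C@H](C)C2 | intermediate
26 | methyl (3R)-3-[(2S,3R,4aRS)-7-methoxy-2,3-dimethyl-4a-(2-methylbut-3-en-2-yl)-5-oxo-3,4,4a,5-tetrahydro-2H-chromen-6-yl]hexanoate | CCC[C@H](CC(=O)OC)C1=C(OC)C=C2O[C@@H](C)[C@H](C)CC2(C(C)(C)C=C)C1=O | intermediate
27 | methyl (3R)-3-[(2S,3R,8RS)-7-methoxy-2,3-dimethyl-8-(3-methylbut-2-en-1-yl)-5-oxo-3,4,5,8-tetrahydro-2H-chromen-6-yl]hexanoate | CCC[C@H](CC(=O)OC)C1=C(OC)C(CC=C(C)C)C2=C(C[C@@H](C)[C@H](C)O2)C1=O | intermediate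
28 | methyl (3R)-3-[(2S,3R)-5-hydroxy-7-methoxy-2,3-dimethyl-8-(3-methylbut-2-en-1-yl)-3,4-dihydro-2H-chromen-6-yl]hexanoate | CCC[C@H](CC(=O)OC)c1c(O)c2c(c(CC=C(C)C)c1OC)O[C@@H](C)[C@H](C)C2 | intermediate
29 | (3R)-3-[(2S,3R)-5-hydroxy-7-methoxy-2,3-dimethyl-8-(3-methylbut-2-en-1-yl)-3,4-dihydro-2H-chromen-6-yl]hexanoic acid | CCC[C@H](CC(=O)O)c1c(O)c2c(c(CC=C(C)C)c1OC)O[C@@H](C)[C@H](C)C2 | target

**Step count**

Total steps: 14.
Longest linear sequence: 12 steps (steps 1–6, then 9–14); steps 7 and 8 form the two-step side branch.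

**Steps most likely to fail**

1. Step 11 (new method). Ionisation of the α-branched, donor-substituted thioester may be too slow under silver and amine activation, or the ketene may be diverted by oligomerisation, by acylation of the phenol as it forms, or by closure through oxygen. The fallback uses known reactions throughout and sets out from 20. Silver-assisted hydrolysis of the thioester (AgOCOCF3, 2,6-lutidine, THF/H2O, rt) should give (2Z)-3-methoxy-2-[(3R)-1-methoxy-1-oxohexan-3-yl]-4-[(2E,5R,6S)-5,6-dimethyloxan-2-ylidene]but-2-enoic acid F1. Ghosez's reagent (1-chloro-N,N,2-trimethylprop-1-en-1-amine, CH2Cl2, 0 °C) converts it without acid into the acyl chloride F2. Et3N in toluene (0 to 60 °C) then removes HCl in the vinylogous sense that is the standard entry to vinyl- and dienylketenes from unsaturated acyl chlorides. This gives ketene 21, which closes and enolises through 22, and the route is rejoined at 23.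

2. Step 10. Methylation may go to carbon or to the thioester oxygen, and the dienol ether may be lost by hydrolysis during work-up. The fallback sets out from 19 and masks the C7 oxygen as a silyl ether, whose formation is reliably O-selective. TBSOTf and Et3N (CH2Cl2, −78 °C) give the silyl dienol ether F3. Under the conditions of step 11 this should pass through the silyloxy dienylketene F4 and the silyloxy dienone F5 to the 7-silyloxy phenol F6. K2CO3 and prenyl bromide in acetone give the 5-prenyl 7-silyl diether F7. CsF and MeI in DMF exchange silyl for methyl in one operation, and the route is rejoined at 25.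

3. Step 9. Acyl transfer from the donor-deactivated (vinylogous carbonate) acylbenzotriazole may be sluggish, so that self-condensation of the thioester takes over. The fallback replaces the Claisen condensation by an aldol addition and oxidation and sets out from 12. i-Bu2AlH (CH2Cl2, −78 °C) gives (2E)-2-[(5R,6S)-5,6-dimethyloxan-2-ylidene]ethan-1-ol F8, and MnO2 (CH2Cl2, rt) gives the β-alkoxy enal F9. Soft-enolisation aldol addition of 18 to this aldehyde (MgBr2·OEt2, i-Pr2NEt, CH2Cl2) gives the β-hydroxy thioester F10 as a mixture of diastereomers. Dess–Martin periodinane buffered with NaHCO3 oxidises it to the β-keto thioester, and the route is rejoined at 19.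

**Further compounds**

F1 | step 11 | (2Z)-3-methoxy-2-[(3R)-1-methoxy-1-oxohexan-3-yl]-4-[(2E,5R,6S)-5,6-dimethyloxan-2-ylidene]but-2-enoic acid | CCC[C@H](CC(=O)OC)/C(C(=O)O)=C(OC)\C=C1/CC[C@@H](C)[C@H](C)O1
F2 | step 11 | methyl (3R)-3-{(2Z)-1-chloro-3-methoxy-4-[(2E,5R,6S)-5,6-dimethyloxan-2-ylidene]-1-oxobut-2-en-2-yl}hexanoate | CCC[C@H](CC(=O)OC)/C(C(=O)Cl)=C(OC)\C=C1/CC[C@@H](C)[C@H](C)O1
F3 | step 10 | S-phenyl (2Z)-3-[(tert-butyldimethylsilyl)oxy]-2-[(3R)-1-methoxy-1-oxohexan-3-yl]-4-[(2E,5R,6S)-5,6-dimethyloxan-2-ylidene]but-2-enethioate | CCC[C@H](CC(=O)OC)/C(C(=O)Sc1ccccc1)=C(O[Si](C)(C)C(C)(C)C)\C=C1/CC[C@@H](C)[C@H](C)O1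
F4 | step 10 | methyl (3R)-3-{(3E)-3-[(tert-butyldimethylsilyl)oxy]-4-[(2S,3R)-2,3-dimethyl-3,4-dihydro-2H-pyran-6-yl]-1-oxobuta-1,3-dien-2-yl}hexanoate | CCC[C@H](CC(=O)OC)C(=C=O)/C(O[Si](C)(C)C(C)(C)C)=C\C1=CC[C@@H](C)[C@H](C)O1
F5 | step 10 | methyl (3R)-3-{(2S,3R,4aRS)-7-[(tert-butyldimethylsilyl)oxy]-2,3-dimethyl-5-oxo-3,4,4a,5-tetrahydro-2H-chromen-6-yl}hexanoate | CCC[C@H](CC(=O)OC)C1=C(O[Si](C)(C)C(C)(C)C)C=C2O[C@@H](C)[C@H](C)CC2C1=O
F6 | step 10 | methyl (3R)-3-{(2S,3R)-7-[(tert-butyldimethylsilyl)oxy]-5-hydroxy-2,3-dimethyl-3,4-dihydro-2H-chromen-6-yl}hexanoate | CCC[C@H](CC(=O)OC)c1c(O)c2c(cc1O[Si](C)(C)C(C)(C)C)O[C@@H](C)[C@H](C)C2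
F7 | step 10 | methyl (3R)-3-{(2S,3R)-7-[(tert-butyldimethylsilyl)oxy]-2,3-dimethyl-5-[(3-methylbut-2-en-1-yl)oxy]-3,4-dihydro-2H-chromen-6-yl}hexanoate | CCC[C@H](CC(=O)OC)c1c(OCC=C(C)C)c2c(cc1O[Si](C)(C)C(C)(C)C)O[C@@H](C)[C@H](C)C2
F8 | step 9 | (2E)-2-[(5R,6S)-5,6-dimethyloxan-2-ylidene]ethan-1-ol | OC/C=C1\CC[C@@H](C)[C@H](C)O1
F9 | step 9 | (2E)-2-[(5R,6S)-5,6-dimethyloxan-2-ylidene]acetaldehyde | O=C/C=C1\CC[C@@H](C)[C@H](C)O1
F10 | step 9 | methyl (3R)-3-{(2RS,3RS)-3-hydroxy-4-[(2E,5R,6S)-5,6-dimethyloxan-2-ylidene]-1-oxo-1-(phenylsulfanyl)butan-2-yl}hexanoate | CCC[C@H](CC(=O)OC)C(C(=O)Sc1ccccc1)C(O)/C=C1\CC[C@@H](C)[C@H](C)O1
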